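**Retrosynthetic overview**
- The C50 skeleton is cut as C15 + C20 + C15: C7=C8 by Wittig and C7'=C8' by Julia–Kocienski olefination on purchased all-E crocetin dialdehyde; the last step reduces the side-chain ester to the allylic alcohol.
- Acyclic end: a C15 phosphonium salt from (S)-α-terpineol; ring ozonolysis keeps the stereocentre that becomes C2, followed by prenyl Wittig, dehydrogenation, vinyl addition and salt formation.
- Cyclic end: a sulfone from a trans-2',6'-disubstituted ring alcohol. Its C6'–C7' bond is made under blue light by deoxygenative allylchromium addition to formaldehyde, trans to the C2' chain.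
- The only ring is formed early, by ozonolysis/aldol ring enlargement of (S)-α-campholenic aldehyde (C2' bought), then α-methylation and 1,2-reduction.

Assumption: the SMILES is read as the all-E (2R,2'S,6'R) isomer with the two ring substituents trans; (S)-α-campholenic aldehyde (the rearrangement product of (−)-α-pinene oxide) and all-E crocetin dialdehyde are taken as purchasable; locants such as C2, C6', C7' are carotenoid locants.

**Route**

Step 1
Reactants: 1 (S)-α-terpineol
Product: 3 4-[(3S)-5-hydroxy-2,2-dimethyloxolan-3-yl]butan-2-one (lactol as anomer mixture), via open-chain hydroxy keto aldehyde 2 (not isolated)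
Conditions: O3, CH2Cl2, −78 °C; Me2S, −78 °C → rt
Reagents that add atoms: ozone, [O-][O+]=O
Why: Alkene ozonolysis with reductive work-up cleaves only the ring double bond, leaves the stereocentre (future C2) untouched, and the hydroxy aldehyde closes to the five-membered lactol.

Step 2
Reactants: 3 lactol
Product: 4 (5S)-5-(2-hydroxypropan-2-yl)-8-methylnon-7-en-2-one
Conditions: i-PrPPh3I (2.5 equiv), n-BuLi (2.4 equiv), THF, 0 °C; then 3, −78 °C → rt
Reagents that add atoms: isopropyltriphenylphosphonium iodide, CC(C)[P+](c1ccccc1)(c1ccccc1)c1ccccc1.[I-]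
Why: Wittig olefination of the aldehyde released from the lactol installs the prenyl group; the hindered isopropylidene ylide reacts with the aldehyde far faster than with the methyl ketone.

Step 3
Reactants: 4 hydroxy ketone
Product: 5 (3E,5R)-5-(2-hydroxypropan-2-yl)-8-methylnona-3,7-dien-2-one
Conditions: IBX (2.2 equiv), 4-methoxypyridine N-oxide (2.2 equiv), DMSO, rt
Reagents that add atoms: none
Why: IBX dehydrogenation of a ketone can only occur towards the CH2CH2 side (the methyl side has no β-hydrogen) and gives the E-enone under non-basic conditions that do not enolise the γ-stereocentre.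

Step 4
Reactants: 5 enone
Product: 6 (4E,6R)-6-(2-hydroxypropan-2-yl)-3,9-dimethyldeca-1,4,8-trien-3-ol (C3 epimers)
Conditions: CH2=CHMgBr (3 equiv), THF, −78 → 0 °C; aq NH4Cl
Reagents that add atoms: vinylmagnesium bromide, C=C[Mg]Br
Why: Grignard 1,2-addition to the enone; the new carbinol centre is formed as a mixture, which does not matter because it becomes sp2 in step 5.

Step 5
Reactants: 6 vinyl carbinol
Product: 7 [(2E,4E,6R)-7-hydroxy-3,7-dimethyl-6-(3-methylbut-2-en-1-yl)octa-2,4-dien-1-yl]triphenylphosphonium bromide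
Conditions: PPh3·HBr (1.1 equiv), MeOH/CH2Cl2, 0 °C → rt
Reagents that add atoms: triphenylphosphine hydrobromide, Br.P(c1ccccc1)(c1ccccc1)c1ccccc1
Why: Classical vinyl-carbinol to allylic phosphonium salt conversion (allylic transposition, as in C15 carotenoid salts); the dienyl cation is captured by PPh3 at the unhindered terminus while the non-allylic tertiary alcohol does not ionise.

Step 6
Reactants: 8 (S)-α-campholenic aldehyde
Product: 9 ethyl (2E)-2-methyl-4-[(1S)-2,2,3-trimethylcyclopent-3-en-1-yl]but-2-enoate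
Conditions: Ph3P=C(CH3)CO2Et (1.2 equiv), CH2Cl2, rt
Reagents that add atoms: ethyl 2-(triphenylphosphoranylidene)propanoate, CCOC(=O)C(C)=P(c1ccccc1)(c1ccccc1)c1ccccc1
Why: Wittig reaction with a stabilised ylide gives the E-trisubstituted enoate of the future C2' side chain; the stereocentre is β to the aldehyde and cannot epimerise.

Step 7
Reactants: 9 cyclopentene enoate
Product: 11 ethyl (2E)-4-[(1S)-2,2-dimethyl-3-oxocyclohex-4-en-1-yl]-2-methylbut-2-enoate, via keto aldehyde 10 (not isolated)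
Conditions: O3, CH2Cl2, −78 °C (Sudan Red end point); Me2S, → rt; then piperidine (0.2 equiv), AcOH (0.2 equiv), toluene, 60 °C
Reagents that add atoms: ozone, [O-][O+]=O
Why: Ozone cleaves the electron-rich ring alkene much faster than the enoate, and the methyl ketone (enolisable only at CH3) then undergoes intramolecular aldol condensation onto the aldehyde, enlarging the cyclopentene to the cyclohexenone without touching C2'.

Step 8
Reactants: 11 cyclohexenone
Product: 12 ethyl (2E)-4-[(1R)-4-iodo-2,2-dimethyl-3-oxocyclohex-4-en-1-yl]-2-methylbut-2-enoate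
Conditions: I2 (1.5 equiv), pyridine, CH2Cl2, 0 °C → rt
Reagents that add atoms: iodine, II
Why: Pyridine-mediated α-iodination of a cyclic enone (addition–elimination) is selective for the ring enone; the acyclic trisubstituted enoate does not react.

Step 9
Reactants: 12 α-iodoenone
Product: 13 ethyl (2E)-2-methyl-4-[(1S)-2,2,4-trimethyl-3-oxocyclohex-4-en-1-yl]but-2-enoate
Conditions: trimethylboroxine, Pd(dppf)Cl2 (5 mol%), Cs2CO3, dioxane/H2O, 80 °C
Reagents that add atoms: trimethylboroxine, CB1OB(C)OB(C)O1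
Why: Suzuki–Miyaura methylation of the α-iodoenone places the C5' methyl group regiospecifically.

Step 10
Reactants: 13 methyl enone
Product: 14 ethyl (2E)-4-[(1S)-3-hydroxy-2,2,4-trimethylcyclohex-4-en-1-yl]-2-methylbut-2-enoate (C3 epimers)
Conditions: NaBH4, CeCl3·7H2O, MeOH, 0 °C
Reagents that add atoms: none
Why: Luche 1,2-reduction of the enone spares the ester; the carbinol configuration is irrelevant because this carbon becomes a planar allyl radical in step 11.

Step 11
Reactants: 14 allylic alcohol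
Product: 16 ethyl (2E)-4-[(1S,5R)-5-(hydroxymethyl)-4,6,6-trimethylcyclohex-3-en-1-yl]-2-methylbut-2-enoate, via benzoxazoline adduct 15 (not isolated)
Conditions: 3-phenylbenzoxazolium tetrafluoroborate (1.2 equiv), pyridine (1.2 equiv), MTBE, rt, 20 min; then paraformaldehyde (5 equiv), CrCl2 (10 mol%), 4CzIPN (2 mol%), quinuclidine (30 mol%), DMA, 450 nm LEDs, rt
Reagents that add atoms: formaldehyde (from paraformaldehyde), C=O
Why: Proposed new method: the alcohol is condensed in the flask with the benzoxazolium salt, and photoexcited 4CzIPN oxidises this adduct, which after proton loss and C–O β-scission expels the carbamate and leaves the ring allyl radical (C4'–C5'–C6'); divalent chromium traps the radical at the less hindered C4' terminus and the resulting allylchromium (trivalent) adds to formaldehyde through a six-membered transition state with allyl transposition, so the C–C bond forms at C6' and the alkene returns to C4'=C5'; the equatorial C2' chain makes the C1' methyl cis to it axial, so formaldehyde is delivered to the opposite face and the new CH2OH is trans to the C2' chain (6'R); the reduced photocatalyst returns trivalent chromium to divalent chromium, so the step is redox neutral; the closest known reactions are photoredox deoxygenative radical generation from benzoxazolium–alcohol adducts (used with nickel) and photoredox/chromium Nozaki–Hiyama-type allylation of aldehydes.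

Step 12
Reactants: 16 ring alcohol
Product: 17 ethyl (2E)-2-methyl-4-[(1S,5R)-4,6,6-trimethyl-5-{[(1-phenyl-1H-tetrazol-5-yl)sulfanyl]methyl}cyclohex-3-en-1-yl]but-2-enoate
Conditions: 1-phenyl-1H-tetrazole-5-thiol, PPh3, DIAD, THF, 0 °C → rt
Reagents that add atoms: 1-phenyl-1H-tetrazole-5-thiol, Sc1nnnn1-c1ccccc1
Why: Mitsunobu thioetherification of the primary alcohol with an acidic thiol; no stereocentre is involved.

Step 13
Reactants: 17 sulfide
Product: 18 ethyl (2E)-2-methyl-4-[(1S,5R)-4,6,6-trimethyl-5-{[(1-phenyl-1H-tetrazol-5-yl)sulfonyl]methyl}cyclohex-3-en-1-yl]but-2-enoate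
Conditions: (NH4)6Mo7O24·4H2O (10 mol%), 30% H2O2, EtOH, 0 °C → rt
Reagents that add atoms: hydrogen peroxide, OO
Why: Molybdate-catalysed peroxide oxidation takes the sulfide to the sulfone and is slow towards trisubstituted alkenes at this temperature.

Step 14
Reactants: 18 sulfone and 19 all-E crocetin dialdehyde (3 equiv)
Product: 20 ethyl (2E)-2-methyl-4-[(1S,5R)-4,6,6-trimethyl-5-[(1E,3E,5E,7E,9E,11E,13E,15E)-3,7,12,16-tetramethyl-17-oxoheptadeca-1,3,5,7,9,11,13,15-octaen-1-yl]cyclohex-3-en-1-yl]but-2-enoate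
Conditions: KN(SiMe3)2 (1.1 equiv) added to 18 and 19, DME, −60 °C → rt
Reagents that add atoms: none
Why: Julia–Kocienski olefination in Barbier mode forms C7'=C8'; the excess dialdehyde ensures mono-olefination, and C6' (β to the sulfone) is not deprotonated.

Step 15
Reactants: 20 apo-aldehyde and 7 phosphonium bromide
Product: 22 ethyl (2E)-4-[(1S,5R)-5-[(1E,3E,5E,7E,9E,11E,13E,15E,17E,19E,21E,23R)-24-hydroxy-3,7,12,16,20,24-hexamethyl-23-(3-methylbut-2-en-1-yl)pentacosa-1,3,5,7,9,11,13,15,17,19,21-undecaen-1-yl]-4,6,6-trimethylcyclohex-3-en-1-yl]-2-methylbut-2-enoate, via phosphorane 21 (not isolated)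
Conditions: NaOEt, EtOH/CH2Cl2, 0 °C → rt; then heptane, reflux (Z to all-E equilibration), crystallisation
Reagents that add atoms: none
Why: Wittig olefination forms C7=C8 and completes the C50 chain; the Z isomers from steps 5, 14 and 15 are equilibrated thermally to the all-E polyene, as is standard for carotenoids.

Step 16
Reactants: 22 C50 ethyl ester
Product: 23 target, (2E)-4-[(1S,5R)-5-[(1E,3E,5E,7E,9E,11E,13E,15E,17E,19E,21E,23R)-24-hydroxy-3,7,12,16,20,24-hexamethyl-23-(3-methylbut-2-en-1-yl)pentacosa-1,3,5,7,9,11,13,15,17,19,21-undecaen-1-yl]-4,6,6-trimethylcyclohex-3-en-1-yl]-2-methylbut-2-en-1-ol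
Conditions: i-Bu2AlH (4 equiv), CH2Cl2, −78 °C; aq potassium sodium tartrate
Reagents that add atoms: none
Why: Hydride 1,2-reduction of the conjugated ester gives the E-allylic alcohol without touching the polyene or any stereocentre.

**Compound list**
1 | (S)-α-terpineol, 2-[(1S)-4-methylcyclohex-3-en-1-yl]propan-2-ol | CC1=CC[C@H](CC1)C(C)(C)O | starting material
2 | (3S)-3-(2-hydroxypropan-2-yl)-6-oxoheptanal | O=CC[C@H](CCC(C)=O)C(C)(C)O | intermediate (not isolated)
3 | 4-[(3S)-5-hydroxy-2,2-dimethyloxolan-3-yl]butan-2-one (anomer mixture) | CC(=O)CC[C@H]1CC(O)OC1(C)C | intermediate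
4 | (5S)-5-(2-hydroxypropan-2-yl)-8-methylnon-7-en-2-one | CC(=O)CC[C@@H](CC=C(C)C)C(C)(C)O | intermediate
5 | (3E,5R)-5-(2-hydroxypropan-2-yl)-8-methylnona-3,7-dien-2-one | CC(=O)/C=C/[C@@H](CC=C(C)C)C(C)(C)O | intermediate
6 | (4E,6R)-6-(2-hydroxypropan-2-yl)-3,9-dimethyldeca-1,4,8-trien-3-ol (C3 epimers) | C=CC(C)(O)/C=C/[C@@H](CC=C(C)C)C(C)(C)O | intermediate
7 | [(2E,4E,6R)-7-hydroxy-3,7-dimethyl-6-(3-methylbut-2-en-1-yl)octa-2,4-dien-1-yl]triphenylphosphonium bromide | CC(C)=CC[C@H](/C=C/C(C)=C/C[P+](c1ccccc1)(c1ccccc1)c1ccccc1)C(C)(C)O.[Br-] | intermediate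
8 | (S)-α-campholenic aldehyde, 2-[(1S)-2,2,3-trimethylcyclopent-3-en-1-yl]acetaldehyde | O=CC[C@@H]1CC=C(C)C1(C)C | starting material
9 | ethyl (2E)-2-methyl-4-[(1S)-2,2,3-trimethylcyclopent-3-en-1-yl]but-2-enoate | CCOC(=O)/C(C)=C/C[C@@H]1CC=C(C)C1(C)C | intermediate
10 | ethyl (2E,5R)-2,6,6-trimethyl-7-oxo-5-(2-oxoethyl)oct-2-enoate | CCOC(=O)/C(C)=C/C[C@H](CC=O)C(C)(C)C(C)=O | intermediate (not isolated)
11 | ethyl (2E)-4-[(1S)-2,2-dimethyl-3-oxocyclohex-4-en-1-yl]-2-methylbut-2-enoate | CCOC(=O)/C(C)=C/C[C@@H]1CC=CC(=O)C1(C)C | intermediate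
12 | ethyl (2E)-4-[(1R)-4-iodo-2,2-dimethyl-3-oxocyclohex-4-en-1-yl]-2-methylbut-2-enoate | CCOC(=O)/C(C)=C/C[C@@H]1CC=C(I)C(=O)C1(C)C | intermediate
13 | ethyl (2E)-2-methyl-4-[(1S)-2,2,4-trimethyl-3-oxocyclohex-4-en-1-yl]but-2-enoate | CCOC(=O)/C(C)=C/C[C@@H]1CC=C(C)C(=O)C1(C)C | intermediate
14 | ethyl (2E)-4-[(1S)-3-hydroxy-2,2,4-trimethylcyclohex-4-en-1-yl]-2-methylbut-2-enoate (C3 epimers) | CCOC(=O)/C(C)=C/C[C@@H]1CC=C(C)C(O)C1(C)C | intermediate
15 | ethyl (2E)-2-methyl-4-[(1S)-2,2,4-trimethyl-3-[(3-phenyl-2,3-dihydro-1,3-benzoxazol-2-yl)oxy]cyclohex-4-en-1-yl]but-2-enoate | CCOC(=O)/C(C)=C/C[C@@H]1CC=C(C)C(OC2Oc3ccccc3N2c2ccccc2)C1(C)C | intermediate (not isolated)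
16 | ethyl (2E)-4-[(1S,5R)-5-(hydroxymethyl)-4,6,6-trimethylcyclohex-3-en-1-yl]-2-methylbut-2-enoate | OC[C@@H]1C(C)=CC[C@@H](C/C=C(\C)C(=O)OCC)C1(C)C | intermediate
17 | ethyl (2E)-2-methyl-4-[(1S,5R)-4,6,6-trimethyl-5-{[(1-phenyl-1H-tetrazol-5-yl)sulfanyl]methyl}cyclohex-3-en-1-yl]but-2-enoate | c1ccccc1-n1nnnc1SC[C@@H]1C(C)=CC[C@@H](C/C=C(\C)C(=O)OCC)C1(C)C | intermediate
18 | ethyl (2E)-2-methyl-4-[(1S,5R)-4,6,6-trimethyl-5-{[(1-phenyl-1H-tetrazol-5-yl)sulfonyl]methyl}cyclohex-3-en-1-yl]but-2-enoate | c1ccccc1-n1nnnc1S(=O)(=O)C[C@@H]1C(C)=CC[C@@H](C/C=C(\C)C(=O)OCC)C1(C)C | intermediate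
19 | crocetin dialdehyde, (2E,4E,6E,8E,10E,12E,14E)-2,6,11,15-tetramethylhexadeca-2,4,6,8,10,12,14-heptaenedial | O=C/C(C)=C/C=C/C(C)=C/C=C/C=C(C)/C=C/C=C(C)/C=O | starting material
20 | ethyl (2E)-2-methyl-4-[(1S,5R)-4,6,6-trimethyl-5-[(1E,3E,5E,7E,9E,11E,13E,15E)-3,7,12,16-tetramethyl-17-oxoheptadeca-1,3,5,7,9,11,13,15-octaen-1-yl]cyclohex-3-en-1-yl]but-2-enoate | O=C/C(C)=C/C=C/C(C)=C/C=C/C=C(C)/C=C/C=C(C)/C=C/[C@@H]1C(C)=CC[C@@H](C/C=C(\C)C(=O)OCC)C1(C)C | intermediate
21 | (6R)-2,6-dimethyl-5-(3-methylbut-2-en-1-yl)-8-(triphenyl-λ5-phosphanylidene)octa-3,6-dien-2-ol (ylide of 7) | CC(C)=CC[C@H](/C=C/C(C)=C/C=P(c1ccccc1)(c1ccccc1)c1ccccc1)C(C)(C)O | intermediate (not isolated)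
22 | ethyl (2E)-4-[(1S,5R)-5-[(1E,3E,5E,7E,9E,11E,13E,15E,17E,19E,21E,23R)-24-hydroxy-3,7,12,16,20,24-hexamethyl-23-(3-methylbut-2-en-1-yl)pentacosa-1,3,5,7,9,11,13,15,17,19,21-undecaen-1-yl]-4,6,6-trimethylcyclohex-3-en-1-yl]-2-methylbut-2-enoate | CC(C)=CC[C@H](/C=C/C(C)=C/C=C/C(C)=C/C=C/C(C)=C/C=C/C=C(C)/C=C/C=C(C)/C=C/[C@@H]1C(C)=CC[C@@H](C/C=C(\C)C(=O)OCC)C1(C)C)C(C)(C)O | intermediate
23 | target, (2R,2'S,6'R) all-E; (2E)-4-[(1S,5R)-5-[(1E,3E,5E,7E,9E,11E,13E,15E,17E,19E,21E,23R)-24-hydroxy-3,7,12,16,20,24-hexamethyl-23-(3-methylbut-2-en-1-yl)pentacosa-1,3,5,7,9,11,13,15,17,19,21-undecaen-1-yl]-4,6,6-trimethylcyclohex-3-en-1-yl]-2-methylbut-2-en-1-ol | CC(C)=CC[C@H](/C=C/C(C)=C/C=C/C(C)=C/C=C/C(C)=C/C=C/C=C(C)/C=C/C=C(C)/C=C/[C@@H]1C(C)=CC[C@@H](C/C=C(\C)CO)C1(C)C)C(C)(C)O | target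

**Totals**
Total step count: 16. Longest linear sequence: 11 steps (steps 6 to 16, from 8).

**Three steps most likely to fail, with fallbacks**

Step 11 (the proposed new step). Risks are a slow or incomplete alcohol–benzoxazolium condensation at the hindered carbinol, interference of the azolium or formaldehyde with the chromium cycle, and attack at C4' instead of C6'. The fallback uses known two-electron organochromium chemistry. It sets out from 14: mesylation in the presence of chloride (MsCl, Et3N, LiCl, CH2Cl2/DMF, 0 °C) gives ethyl (2E)-4-[(1R)-3-chloro-2,2,4-trimethylcyclohex-4-en-1-yl]-2-methylbut-2-enoate F3, formed together with its allylic isomer; both give the same allylchromium. Stoichiometric CrCl2 and paraformaldehyde in THF (Nozaki–Hiyama allylation) then give the same transposing, trans-selective carbonyl addition, and the route is rejoined at 16.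

Step 14. Risks are mono-olefination of the dialdehyde, the hindered β-branched sulfone, and modest E selectivity with an enal. The fallback reverses the polarity of this junction and sets out from 16, using 7 and 19:
- 16 is oxidised with Dess–Martin periodinane to ethyl (2E)-4-[(1S,5R)-5-formyl-4,6,6-trimethylcyclohex-3-en-1-yl]-2-methylbut-2-enoate F4.
- In parallel, 7 and excess 19 (NaOEt, EtOH) give the acyclic-end apo-aldehyde (22R)-23-hydroxy-2,6,11,15,19,23-hexamethyl-22-(3-methylbut-2-en-1-yl)tetracosa-2,4,6,8,10,12,14,16,18,20-decaenal F5.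
- NaBH4 reduces F5 to the corresponding decaene-1,23-diol F6, and PPh3·HBr converts that into the allylic phosphonium bromide F7.
- Wittig reaction of F7 with F4 in 1,2-epoxybutane at 60 °C (no free alkoxide, so C6' is not epimerised), followed by thermal equilibration, rejoins the route at 22.

Step 3. Risks are low conversion of an aliphatic methyl ketone and over-oxidation towards the dienone. The fallback is a Saegusa–Ito sequence and sets out from 4: Me3SiOTf/Et3N (CH2Cl2, 0 °C) gives the internal silyl enol ether trimethyl{[(2Z,5R)-8-methyl-5-{2-[(trimethylsilyl)oxy]propan-2-yl}nona-2,7-dien-2-yl]oxy}silane F1, with the tertiary alcohol silylated as well; any terminal enol ether reverts to 4 on work-up. Stoichiometric Pd(OAc)2 in MeCN dehydrogenates F1 to (3E,5R)-8-methyl-5-{2-[(trimethylsilyl)oxy]propan-2-yl}nona-3,7-dien-2-one F2, and K2CO3 in MeOH removes the silyl ether and rejoins the route at 5.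

Further compounds
F1 | step 3 | trimethyl{[(2Z,5R)-8-methyl-5-{2-[(trimethylsilyl)oxy]propan-2-yl}nona-2,7-dien-2-yl]oxy}silane | C/C(O[Si](C)(C)C)=C/C[C@@H](CC=C(C)C)C(C)(C)O[Si](C)(C)C
F2 | step 3 | (3E,5R)-8-methyl-5-{2-[(trimethylsilyl)oxy]propan-2-yl}nona-3,7-dien-2-one | CC(=O)/C=C/[C@@H](CC=C(C)C)C(C)(C)O[Si](C)(C)C
F3 | step 11 | ethyl (2E)-4-[(1R)-3-chloro-2,2,4-trimethylcyclohex-4-en-1-yl]-2-methylbut-2-enoate | CCOC(=O)/C(C)=C/C[C@@H]1CC=C(C)C(Cl)C1(C)C
F4 | step 14 | ethyl (2E)-4-[(1S,5R)-5-formyl-4,6,6-trimethylcyclohex-3-en-1-yl]-2-methylbut-2-enoate | O=C[C@@H]1C(C)=CC[C@@H](C/C=C(\C)C(=O)OCC)C1(C)C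
F5 | step 14 | (2E,4E,6E,8E,10E,12E,14E,16E,18E,20E,22R)-23-hydroxy-2,6,11,15,19,23-hexamethyl-22-(3-methylbut-2-en-1-yl)tetracosa-2,4,6,8,10,12,14,16,18,20-decaenal | CC(C)=CC[C@H](/C=C/C(C)=C/C=C/C(C)=C/C=C/C(C)=C/C=C/C=C(C)/C=C/C=C(C)/C=O)C(C)(C)O
F6 | step 14 | (2E,4E,6E,8E,10E,12E,14E,16E,18E,20E,22R)-2,6,11,15,19,23-hexamethyl-22-(3-methylbut-2-en-1-yl)tetracosa-2,4,6,8,10,12,14,16,18,20-decaene-1,23-diol | CC(C)=CC[C@H](/C=C/C(C)=C/C=C/C(C)=C/C=C/C(C)=C/C=C/C=C(C)/C=C/C=C(C)/CO)C(C)(C)O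
F7 | step 14 | [(2E,4E,6E,8E,10E,12E,14E,16E,18E,20E,22R)-23-hydroxy-2,6,11,15,19,23-hexamethyl-22-(3-methylbut-2-en-1-yl)tetracosa-2,4,6,8,10,12,14,16,18,20-decaen-1-yl]triphenylphosphonium bromide | CC(C)=CC[C@H](/C=C/C(C)=C/C=C/C(C)=C/C=C/C(C)=C/C=C/C=C(C)/C=C/C=C(C)/C[P+](c1ccccc1)(c1ccccc1)c1ccccc1)C(C)(C)O.[Br-]
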